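**Retrosynthetic overview**

1. Atom numbers: ring C1(OH)–C2H2–C3HCl–C4(Br)(C15H3)–C5H2–C6H2; side chain C7(=C14H2)–C8H2–C9H2–C10H(OH)–C11(=C12H2)–C13H3.
2. The C1–OH is traced back through a Mislow–Evans [2,3] shift (sulfur on C14) and a 1,4-hydrothiolation to the diene C6=C1–C7=C14.
3. Enabling feature: ring atom C1 carries the 1,1-disubstituted alkene C7=C14H2. Atoms C6, C1, C7 and C14 are therefore the 1-(alk-1-en-2-yl)cyclohexene retron of an exo ring-closing enyne metathesis. Cutting C1–C6 gives an acyclic 1,7-enyne (C6H=C14H2 plus C1≡C7), and the neutral ruthenium carbene tolerates C3–Cl and C4–Br.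
4. The enyne comes from the acetylide of the C1/C7–C13 alkyne (C10 set by CBS reduction) and the C2 triflate of the C2–C6/C14/C15 unit. C3 and C4 are set on the open chain by enantioselective anti-dichlorination of a (Z)-allylic alcohol, followed by retentive Cl→Br exchange at C4. BrCl addition to the finished cyclohexene would instead put Cl on C4 and open diaxially to the wrong diastereomer.
5. Ring order: the cyclohexane is the only ring, and it is closed once, in the key step.

Key step: step 11

Remark: in step 7 the ligand enantiomer that leads to the (2R,3R) series is used. The allylic sulfide of step 12 may form as an E/Z mixture at C1=C7, which does not matter because both isomers converge in step 13.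

**Step 1**
Reactants: 1 pent-4-ynoic acid
Product: 3 N-methoxy-N-methylpent-4-ynamide, via acyl imidazolide 2 (not isolated)
Conditions: 1,1'-carbonyldiimidazole, CH2Cl2, 0 °C to rt; then MeNH(OMe)·HCl, rt
Reagents that add atoms: N,O-dimethylhydroxylamine hydrochloride, CNOC.Cl
Why: Activation of the acid as the acyl imidazolide followed by aminolysis is the standard Weinreb amide synthesis, leaves the terminal alkyne untouched and creates no stereocentre.

**Step 2**
Reactants: 3 N-methoxy-N-methylpent-4-ynamide; 4 isopropenylmagnesium bromide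
Product: 5 2-methylhept-1-en-6-yn-3-one
Conditions: CH2=C(CH3)MgBr (2.2 equiv), THF, −78 to 0 °C; then H2O
Reagents that add atoms: none
Why: In this Weinreb ketone synthesis the first equivalent of Grignard reagent only deprotonates the alkyne, and the second forms the chelated tetrahedral adduct, which cannot over-add and collapses to the enone on quench.

**Step 3**
Reactants: 5 2-methylhept-1-en-6-yn-3-one
Product: 6 (3R)-2-methylhept-1-en-6-yn-3-ol
Conditions: (S)-2-methyl-CBS-oxazaborolidine (10 mol %), catecholborane, toluene, −78 °C; then H2O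
Reagents that add atoms: none
Why: In the Corey–Bakshi–Shibata reduction the isopropenyl group acts as the large substituent and the CH2CH2 chain as the small one, so the (S)-catalyst should deliver hydride to the face that gives (R) at C10, and catecholborane at low temperature does not hydroborate the alkyne or the alkene.

**Step 4**
Reactants: 6 (3R)-2-methylhept-1-en-6-yn-3-ol
Product: 7 tert-butyl(dimethyl){[(3R)-2-methylhept-1-en-6-yn-3-yl]oxy}silane
Conditions: TBSCl, imidazole, DMF, rt
Reagents that add atoms: tert-butyldimethylsilyl chloride, CC(C)(C)[Si](C)(C)Cl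
Why: Standard silylation masks the C10 hydroxyl against n-BuLi, peracid and phosphite, and its bulk also shields the neighbouring C11=C12 alkene.

**Step 5**
Reactants: 8 but-2-yn-1-ol
Product: 10 (2Z)-3-iodobut-2-en-1-ol, via cyclic alkenylalanate 9 (not isolated)
Conditions: NaAlH2(OCH2CH2OMe)2, THF, 0 °C to rt; then I2, −78 °C; then H2O
Reagents that add atoms: iodine, II
Why: Hydroxyl-directed trans-hydroalumination places aluminium on the methyl-bearing carbon inside a five-membered alkoxyaluminate ring, and iodinolysis with retention fixes iodine cis to CH2OH (Z).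

**Step 6**
Reactants: 10 (2Z)-3-iodobut-2-en-1-ol; 11 allyltributylstannane
Product: 12 (2Z)-3-methylhexa-2,5-dien-1-ol
Conditions: PdCl2(MeCN)2 (5 mol %), DMF, rt
Reagents that add atoms: none
Why: Stille coupling of an alkenyl iodide proceeds with retention, so C5 ends cis to C2 as the later ring requires, and the mild conditions avoid conjugation of the skipped diene.

**Step 7**
Reactants: 12 (2Z)-3-methylhexa-2,5-dien-1-ol
Product: 13 (2R,3R)-2,3-dichloro-3-methylhex-5-en-1-ol
Conditions: tBuOCl, ClTi(OiPr)3, chiral tridentate Schiff-base ligand (15 mol %), hexanes, −20 °C; then H2O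
Reagents that add atoms: tert-butyl hypochlorite, CC(C)(C)OCl; chlorotitanium triisopropoxide, CC(C)O[Ti](Cl)(OC(C)C)OC(C)C
Why: In the titanium/Schiff-base-catalysed enantioselective dichlorination of allylic alcohols, anti addition to the (Z)-alkene fixes the relative configuration of C3 and C4, the ligand on the substrate-bound titanium alkoxide fixes the absolute one, regiochemistry is not an issue, and the undirected monosubstituted alkene is left alone.

**Step 8**
Reactants: 13 (2R,3R)-2,3-dichloro-3-methylhex-5-en-1-ol
Product: 16 (2R,3R)-3-bromo-2-chloro-3-methylhex-5-en-1-ol, via alkoxydibromoborane 14 (not isolated), via exchanged alkoxyborane 15 (not isolated)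
Conditions: BBr3 (1.2 equiv), 2,6-di-tert-butylpyridine (1.2 equiv), CH2Cl2, −78 to −20 °C; then H2O
Reagents that add atoms: boron tribromide, BrB(Br)Br
Why: Proposed new method: the primary alcohol first becomes the alkoxydibromoborane, whose boron lies within a six-membered array (B–O–C2–C3–C4–Cl) of the only ionisable (tertiary) chloride, abstracts it and returns bromide to the same face of the tight ion pair while the vicinal C3–Cl shields the rear face in a chloronium-like manner, so that C4 should be substituted with retention and C3–Cl stays, driven by the stronger B–Cl bond; the closest known reaction types are BBr3 halogen exchange of tertiary alkyl chlorides and the stereospecific ionisation of vicinal dihalides through halonium ions.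

**Step 9**
Reactants: 16 (2R,3R)-3-bromo-2-chloro-3-methylhex-5-en-1-ol
Product: 17 (2R,3R)-3-bromo-2-chloro-3-methylhex-5-en-1-yl trifluoromethanesulfonate
Conditions: Tf2O, 2,6-lutidine, CH2Cl2, −78 °C; rapid cold filtration through silica
Reagents that add atoms: trifluoromethanesulfonic anhydride, O=S(=O)(OS(=O)(=O)C(F)(F)F)C(F)(F)F
Why: O-Triflation with a hindered base at low temperature turns the inductively deactivated β-chloro primary carbinol into an electrophile reactive enough for substitution far below the temperature at which the halides are affected.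

**Step 10**
Reactants: 7 tert-butyl(dimethyl){[(3R)-2-methylhept-1-en-6-yn-3-yl]oxy}silane; 17 (2R,3R)-3-bromo-2-chloro-3-methylhex-5-en-1-yl trifluoromethanesulfonate
Product: 19 (3R,9R,10R)-10-bromo-9-chloro-2,10-dimethyl-3-(tert-butyldimethylsilyloxy)trideca-1,12-dien-6-yne, via lithium acetylide 18 (not isolated)
Conditions: 7, n-BuLi, THF, −78 °C; DMPU; then 17, −78 to −30 °C
Reagents that add atoms: none
Why: SN2 alkylation of a lithium acetylide by a primary triflate forms C1–C2 at temperatures where elimination at the tertiary bromide should be slow, and no stereocentre takes part.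

**Step 11**
Reactants: 19 (3R,9R,10R)-10-bromo-9-chloro-2,10-dimethyl-3-(tert-butyldimethylsilyloxy)trideca-1,12-dien-6-yne
Product: 20 tert-butyl({(3R)-6-[(4R,5R)-4-bromo-5-chloro-4-methylcyclohex-1-en-1-yl]-2-methylhepta-1,6-dien-3-yl}oxy)dimethylsilane
Conditions: second-generation Grubbs catalyst RuCl2(=CHPh)(H2IMes)(PCy3) (5–10 mol %), ethene (1 atm), CH2Cl2 (0.005 M), 40 °C
Reagents that add atoms: none
Why: The ruthenium carbene is loaded on the only monosubstituted alkene (C6=C14) and adds across the tethered alkyne C1≡C7 to a ruthenacyclobutene, which opens to a vinylcarbene on C7 and is released by methylene transfer, so that C6 becomes bonded to C1 and the former terminal CH2 (C14) ends on C7 as the exo-methylene of the target. The closest known reaction type is ring-closing enyne metathesis of 1,7-enynes with internal alkynes to 1-(alk-1-en-2-yl)cyclohexenes under ethene. The six-membered ring closes in the exo mode (C1 in the ring, C7 outside), which is preferred over the seven-membered endo mode by ring size and by the fully substituted C4 in the tether. No stereocentre is created, C3, C4 and C10 are spectators, and the ring formed here is the element that later controls C1. The step needs initiation at C6=C14 rather than at the hindered 1,1-disubstituted C11=C12 next to the silyl ether, and it needs both C–X bonds to survive, which the absence of base, reductant and Lewis acid secures. In one isomerisation the acyclic chain thus gains the carbocycle, the C1–C6 bond and the C7=C14 alkene.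

**Step 12**
Reactants: 20 tert-butyl({(3R)-6-[(4R,5R)-4-bromo-5-chloro-4-methylcyclohex-1-en-1-yl]-2-methylhepta-1,6-dien-3-yl}oxy)dimethylsilane
Product: 21 ({(3R)-6-[(3R,4R)-4-bromo-3-chloro-4-methylcyclohexylidene]-2-methyl-7-(phenylsulfanyl)hept-1-en-3-yl}oxy)(tert-butyl)dimethylsilane
Conditions: PhSH (1.0 equiv), 2,2-dimethoxy-2-phenylacetophenone (5 mol %), 365 nm, toluene, 0 °C
Reagents that add atoms: thiophenol, Sc1ccccc1
Why: In this radical 1,4-hydrothiolation of a conjugated diene the thiyl radical adds to the unhindered terminus C14, the delocalised allyl radical takes hydrogen from PhSH at its less hindered end C6, the reversible addition to the isolated C11=C12 is not productive with one equivalent of thiol, and stabilised allyl and thiyl radicals do not abstract bromine.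

**Step 13**
Reactants: 21 ({(3R)-6-[(3R,4R)-4-bromo-3-chloro-4-methylcyclohexylidene]-2-methyl-7-(phenylsulfanyl)hept-1-en-3-yl}oxy)(tert-butyl)dimethylsilane
Product: 24 (1S,3R,4R)-4-bromo-1-[(5R)-5-(tert-butyldimethylsilyloxy)-6-methylhepta-1,6-dien-2-yl]-3-chloro-4-methylcyclohexan-1-ol, via allylic sulfoxide 22 (not isolated), via allylic sulfenate 23 (not isolated)
Conditions: mCPBA (1.0 equiv), CH2Cl2, −78 °C; then P(OMe)3, MeOH, −78 °C to rt
Reagents that add atoms: 3-chloroperoxybenzoic acid, O=C(OO)c1cccc(Cl)c1
Why: Sulfur is oxidised much faster than any alkene at −78 °C, and the Mislow–Evans [2,3] shift, pulled forward by the thiophile, restores C7=C14 and delivers oxygen to C1 on the ring face opposite the axial C3–Cl of the favoured chair (Cl and Br axial, CH3 equatorial), that is cis to Br, which should set (1S).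

**Step 14**
Reactants: 24 (1S,3R,4R)-4-bromo-1-[(5R)-5-(tert-butyldimethylsilyloxy)-6-methylhepta-1,6-dien-2-yl]-3-chloro-4-methylcyclohexan-1-ol
Product: 25 (1S,3R,4R)-4-bromo-3-chloro-1-[(5R)-5-hydroxy-6-methylhepta-1,6-dien-2-yl]-4-methylcyclohexan-1-ol
Conditions: HF·pyridine, pyridine, THF, 0 °C to rt
Reagents that add atoms: none
Why: Buffered fluoride cleavage of the silyl ether is neither basic enough to eliminate the tertiary bromide nor acidic enough to ionise the tertiary allylic alcohol.

**Compound list**

1 | pent-4-ynoic acid | C#CCCC(=O)O | starting material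
2 | 1-(1H-imidazol-1-yl)pent-4-yn-1-one | C#CCCC(=O)n1ccnc1 | intermediate
3 | N-methoxy-N-methylpent-4-ynamide | C#CCCC(=O)N(C)OC | intermediate
4 | isopropenylmagnesium bromide | C=C(C)[Mg]Br | starting material
5 | 2-methylhept-1-en-6-yn-3-one | C=C(C)C(=O)CCC#C | intermediate
6 | (3R)-2-methylhept-1-en-6-yn-3-ol | C=C(C)[C@H](O)CCC#C | intermediate
7 | tert-butyl(dimethyl){[(3R)-2-methylhept-1-en-6-yn-3-yl]oxy}silane | C=C(C)[C@H](O[Si](C)(C)C(C)(C)C)CCC#C | intermediate
8 | but-2-yn-1-ol | CC#CCO | starting material
9 | sodium 2,2-bis(2-methoxyethoxy)-3-methyl-2,5-dihydro-1,2-oxaaluminol-2-uide (cyclic alkenylalanate) | [Na+].CC1=CCO[Al-]1(OCCOC)OCCOC | intermediate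
10 | (2Z)-3-iodobut-2-en-1-ol | C/C(I)=C/CO | intermediate
11 | allyltributylstannane | C=CC[Sn](CCCC)(CCCC)CCCC | starting material
12 | (2Z)-3-methylhexa-2,5-dien-1-ol | C/C(CC=C)=C/CO | intermediate
13 | (2R,3R)-2,3-dichloro-3-methylhex-5-en-1-ol | C=CC[C@@](C)(Cl)[C@H](Cl)CO | intermediate
14 | dibromo{[(2R,3R)-2,3-dichloro-3-methylhex-5-en-1-yl]oxy}borane | C=CC[C@@](C)(Cl)[C@H](Cl)COB(Br)Br | intermediate
15 | bromo(chloro){[(2R,3R)-3-bromo-2-chloro-3-methylhex-5-en-1-yl]oxy}borane | C=CC[C@@](C)(Br)[C@H](Cl)COB(Br)Cl | intermediate
16 | (2R,3R)-3-bromo-2-chloro-3-methylhex-5-en-1-ol | C=CC[C@@](C)(Br)[C@H](Cl)CO | intermediate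
17 | (2R,3R)-3-bromo-2-chloro-3-methylhex-5-en-1-yl trifluoromethanesulfonate | C=CC[C@@](C)(Br)[C@H](Cl)COS(=O)(=O)C(F)(F)F | intermediate
18 | lithium acetylide of 7 | C=C(C)[C@H](O[Si](C)(C)C(C)(C)C)CCC#C[Li] | intermediate
19 | (3R,9R,10R)-10-bromo-9-chloro-2,10-dimethyl-3-(tert-butyldimethylsilyloxy)trideca-1,12-dien-6-yne | C=CC[C@@](C)(Br)[C@H](Cl)CC#CCC[C@@H](O[Si](C)(C)C(C)(C)C)C(C)=C | intermediate
20 | tert-butyl({(3R)-6-[(4R,5R)-4-bromo-5-chloro-4-methylcyclohex-1-en-1-yl]-2-methylhepta-1,6-dien-3-yl}oxy)dimethylsilane | C=C(C)[C@H](O[Si](C)(C)C(C)(C)C)CCC(=C)C1=CC[C@@](C)(Br)[C@H](Cl)C1 | intermediate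
21 | ({(3R)-6-[(3R,4R)-4-bromo-3-chloro-4-methylcyclohexylidene]-2-methyl-7-(phenylsulfanyl)hept-1-en-3-yl}oxy)(tert-butyl)dimethylsilane (alkene C1=C7 as E/Z mixture) | C=C(C)[C@H](O[Si](C)(C)C(C)(C)C)CCC(CSc1ccccc1)=C1CC[C@@](C)(Br)[C@H](Cl)C1 | intermediate
22 | S-oxide of 21 (allylic phenyl sulfoxide, both configurations at sulfur) | C=C(C)[C@H](O[Si](C)(C)C(C)(C)C)CCC(CS(=O)c1ccccc1)=C1CC[C@@](C)(Br)[C@H](Cl)C1 | intermediate
23 | benzenesulfenate ester of 24 (O–SPh on C1) | C=C(C)[C@H](O[Si](C)(C)C(C)(C)C)CCC(=C)[C@]1(OSc2ccccc2)CC[C@@](C)(Br)[C@H](Cl)C1 | intermediate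
24 | (1S,3R,4R)-4-bromo-1-[(5R)-5-(tert-butyldimethylsilyloxy)-6-methylhepta-1,6-dien-2-yl]-3-chloro-4-methylcyclohexan-1-ol | C=C(C)[C@H](O[Si](C)(C)C(C)(C)C)CCC(=C)[C@]1(O)CC[C@@](C)(Br)[C@H](Cl)C1 | intermediate
25 | (1S,3R,4R)-4-bromo-3-chloro-1-[(5R)-5-hydroxy-6-methylhepta-1,6-dien-2-yl]-4-methylcyclohexan-1-ol | C=C(C)[C@H](O)CCC(=C)[C@]1(O)CC[C@@](C)(Br)[C@H](Cl)C1 | target

**Step count**

Total step count: 14.
Longest linear sequence: 10 steps (steps 5 to 14, from but-2-yn-1-ol).

**Steps most likely to fail**

**Step 8 (Proposed new method).** After ionisation at C4 the ion pair may lose its facial memory, which would epimerise C4. It may also lose a proton to give alkenes, or let chlorine migrate from C3.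

The fallback uses known chemistry only. It sets out from 12 and rejoins the route at 16. Sharpless asymmetric epoxidation (Ti(OiPr)4, L-(+)-diethyl tartrate, tBuOOH, 4 Å sieves, CH2Cl2, −20 °C) should give [(2S,3R)-3-allyl-3-methyloxiran-2-yl]methanol F1. Borate-directed opening of this 2,3-epoxy alcohol by chloride at the less substituted epoxide carbon, with inversion (LiCl, B(OMe)3, DMF), should give (2R,3R)-2-chloro-3-methylhex-5-ene-1,3-diol F2. Me3SiBr (excess, CHCl3, 0 °C) replaces tertiary hydroxyl groups much faster than primary ones. The primary hydroxyl is only silylated and is freed again on work-up, so this should give 16. The neighbouring chlorine is again relied on for retention at C4.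

**Step 13.** Oxygen transfer to C1 may show poor facial selectivity. The sulfoxide–sulfenate equilibrium at the tetrasubstituted alkene may also be too unfavourable for interception.

The fallback replaces substrate control by reagent control. It sets out from 20, bypasses 21, and rejoins the route at 24. Shi epoxidation of the more electron-rich trisubstituted diene alkene C1=C6 uses the fructose-derived ketone of the enantiomeric series that attacks the face anti to C3–Cl, with KHSO5 and K2CO3 buffer in MeCN/dimethoxymethane/H2O at 0 °C. It should give 4-bromo-3-chloro-4-methyl-1-[(5R)-5-(tert-butyldimethylsilyloxy)-6-methylhepta-1,6-dien-2-yl]-7-oxabicyclo[4.1.0]heptane with the oxygen cis to bromine F3. Hydride attack at the less substituted epoxide carbon C6 (LiBHEt3, THF, −78 °C) should then give 24.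

**Step 11.** Ring closure may be overtaken by seven-membered endo closure, by simple cross metathesis of the alkyne with ethene, or by catalyst decay.

The fallback separates the two events. It sets out from 19 and rejoins the route at 20. Deliberate ethene–alkyne cross metathesis (same ruthenium catalyst, ethene at elevated pressure, CH2Cl2) should give (3R,9R,10R)-10-bromo-9-chloro-2,10-dimethyl-6,7-dimethylidene-3-(tert-butyldimethylsilyloxy)trideca-1,12-diene F4. A diene–ene ring-closing metathesis between C6H=CH2 and C1=CH2, run in high dilution under argon, should then give 20.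

**Further compounds**

F1 | step 8 | [(2S,3R)-3-allyl-3-methyloxiran-2-yl]methanol | C=CC[C@@]1(C)O[C@H]1CO
F2 | step 8 | (2R,3R)-2-chloro-3-methylhex-5-ene-1,3-diol | C=CC[C@@](C)(O)[C@H](Cl)CO
F3 | step 13 | 4-bromo-3-chloro-4-methyl-1-[(5R)-5-(tert-butyldimethylsilyloxy)-6-methylhepta-1,6-dien-2-yl]-7-oxabicyclo[4.1.0]heptane, oxygen cis to bromine | C=C(C)[C@H](O[Si](C)(C)C(C)(C)C)CCC(=C)[C@@]12O[C@H]2C[C@@](C)(Br)[C@H](Cl)C1
F4 | step 11 | (3R,9R,10R)-10-bromo-9-chloro-2,10-dimethyl-6,7-dimethylidene-3-(tert-butyldimethylsilyloxy)trideca-1,12-diene | C=CC[C@@](C)(Br)[C@H](Cl)CC(=C)C(=C)CC[C@@H](O[Si](C)(C)C(C)(C)C)C(C)=C
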